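The numbers belong to no real substance; the flask was simulated.

- The leftover I watch in this flask is the target still dissolved and waiting to crystallise, since the side reaction takes starting material and dissolved target, and each side product costs two units of the charge.

starting material 0.90 M; reagent in the second phase 2.00 equiv; time 2.0 h; volume of the second phase over the first 2.0

* how much target and crystals together there is at 2.0 h, in percent of the starting material charged
* concentration of target in solution at 1.0 h, in percent of saturation
* the change that raises the amount of target and crystals together at 2.0 h, in percent of the starting material charged most ("none" if none brings more than 2 percentage points) (alpha / beta / epsilon / zeta / none)
* amount of target and crystals together at 2.0 h, in percent of the starting material charged, after beta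

- percent here means starting material units held: one side product counts as two
- what is said of target includes crystals
- in the second phase: reagent in the second phase; everything else is in the first
- charges count per volume of the first phase; a concentration in a rate is the amount of a species over the volume of its own phase; every rate counts per litre of the first phase
- crystals is a solid; its amount is given per volume of the solution
- run time (flask): 2.0 h

- alpha: doubling the amount of reagent in the second phase, all else as stated
- beta: doubling the transfer coefficient of step 4, all else as stated
- epsilon: doubling the solubility in step 3, all else as stated
- zeta: doubling the dissolution coefficient of step 3, all else as stated

    starting material + reagent in the reaction phase → target (k1 = 0.260 /M/min)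
    target ⇌ isomer of the product (K2 = 9.0, k2 = 0.00830 /min)
    crystals ⇌ target, rate k3*(cs3 - [target]) while solid is left; crystals form when [target] > cs3 (cs3 = 15 mM, k3 = 0.544 /min)
    reagent in the reaction phase ⇌ reagent in the second phase, rate k4*([reagent in the reaction phase] - [reagent in the second phase]/K4) per volume of the first phase (K4 = 0.949, k4 = 0.0697 /min)
    reagent in the reaction phase + target → over-reacted product (k5 = 0.0611 /M/min)
    starting material + target → side product (k6 = 0.0529 /M/min)

- I turn the question round and ask what "none" would require, and I begin with the dissolved target. At onset, the reagent in the reaction phase settles where transfer balances consumption, at 0.218 M, or 24.2% of the charge.
- While crystals grow, a quasi-steady state holds the dissolved target above solubility: formation of target balances crystallisation. That excess starts at 10.4% of the charge, and I neglect the solubility, 1.67%, as smaller.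
- Dividing the side reaction by the main reaction cancels the reagent. What remains is the toll, the fraction of target lost per target made at the start, namely the side rate constant times the starting concentration over the dissolution coefficient: 8.75%.
- The toll shrinks with the starting material, so I join its two ends, the full toll and zero. The mean is half of it, and two units per event bring the loss back to one toll, about 8.75% of the charge.
- Doubling the dissolution coefficient halves that loss, so zeta should gain 4.4 percentage points, above the margin of 2 points. For zeta to bring no more than the margin, the toll would have to stand under half of its value here. The reagent has cancelled, so I expect little from beta. I commit to zeta, with y reckoned at 91.2% before over-reaction and isomer take their part; my reckoning stops there, and the forecast's y is lower than this figure.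
- The forecast gives 80%, 110%, zeta and 79.5%, on the ground that “That supersaturation scales inversely with the dissolution coefficient”.
- The flask gives 82.6%, 117%, zeta and 82.5%, so the forecast's saturation lies 7.0 points low. With the side reaction struck out, y reads 91.9%. Zeta brings 4.4 points, beside the 4.4 points I reckoned from the toll.

- In the neighbour flask with 0.23 M of starting material, the toll is 2.24%. Its onset excess, 6.23%, is close to the solubility, 6.52%, so the term I neglected is no longer small and the toll reads low there. That neighbour flask shows 7.60% of side product, more than the toll.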